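**Retrosynthetic overview**
- The target is a 4'-silyl-protected prenylchromenol after desilylation; its C6 prenyl group comes from an aromatic Claisen rearrangement of the 1,1-dimethylallyl ether of the 5-hydroxychromene, whose only free ortho carbon is C6.
- The pyran ring is the only ring built: aldol-type condensation and 6π-electrocyclisation of a 5-(arylethyl)resorcinol with 3-methylbut-2-enal at the carbon between the two hydroxyls.
- The bibenzyl resorcinol comes from a stilbene by one hydrogenation that also removes two benzyl ethers.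
- Key C–C bond (central bond of the bibenzyl): intermolecular Perkin-type aldol condensation of 3,5-bis(benzyloxy)benzaldehyde with (4-hydroxyphenyl)acetic acid, followed by decarboxylation.
- Ring order: both benzene rings are purchased; the pyran ring is formed in step 6.

Assumption: the target has no stereocentre and its only ring alkene is geometrically fixed, so it is achiral and "single enantiomer" means the constitution shown.

**Route**

Step 1
Reactants: 1 3,5-bis(benzyloxy)benzaldehyde; 2 (4-hydroxyphenyl)acetic acid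
Product: 3 (2E)-2-[4-(acetyloxy)phenyl]-3-[3,5-bis(benzyloxy)phenyl]prop-2-enoic acid
Conditions: Ac2O, Et3N, 115 °C, 10 h; then H2O, 60 °C; dilute HCl; recrystallise
Reagents that add atoms: acetic anhydride, CC(=O)OC(C)=O
Why: Perkin condensation (aldol-type addition of the mixed-anhydride enolate of the arylacetic acid to the aldehyde, then elimination) gives the E acid with the two aryl groups cis, the phenol being acetylated in the flask.

Step 2
Reactants: 3 (2E)-2-[4-(acetyloxy)phenyl]-3-[3,5-bis(benzyloxy)phenyl]prop-2-enoic acid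
Product: 4 (2E)-3-[3,5-bis(benzyloxy)phenyl]-2-(4-hydroxyphenyl)prop-2-enoic acid
Conditions: NaOH (aq), THF/MeOH, rt; then HCl to pH 2
Reagents that add atoms: none
Why: Saponification of the aryl acetate is fast at room temperature and leaves the benzyl ethers and the acrylic acid untouched.

Step 3
Reactants: 4 (2E)-3-[3,5-bis(benzyloxy)phenyl]-2-(4-hydroxyphenyl)prop-2-enoic acid
Product: 5 4-{(Z)-2-[3,5-bis(benzyloxy)phenyl]ethenyl}phenol
Conditions: Cu powder, quinoline, 200 °C, 2 h
Reagents that add atoms: none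
Why: Copper-mediated protodecarboxylation of an α-arylcinnamic acid proceeds with retention to the cis-stilbene, and the geometry is immaterial because step 5 saturates the alkene.

Step 4
Reactants: 5 4-{(Z)-2-[3,5-bis(benzyloxy)phenyl]ethenyl}phenol
Product: 6 {4-[(Z)-2-(3,5-bis(benzyloxy)phenyl)ethenyl]phenoxy}tri(propan-2-yl)silane
Conditions: TIPSCl, imidazole, DMF, rt
Reagents that add atoms: triisopropylsilyl chloride, CC(C)[Si](Cl)(C(C)C)C(C)C
Why: Silylation of the single free phenol installs a group that survives hydrogenation, amine catalysis, DBU and heat but leaves with fluoride at the end.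

Step 5
Reactants: 6 {4-[(Z)-2-(3,5-bis(benzyloxy)phenyl)ethenyl]phenoxy}tri(propan-2-yl)silane
Product: 7 5-{2-[4-(triisopropylsilyloxy)phenyl]ethyl}benzene-1,3-diol
Conditions: H2 (1 atm), 10% Pd/C, EtOAc/EtOH, rt
Reagents that add atoms: none
Why: Catalytic hydrogenation saturates the stilbene and hydrogenolyses both benzyl ethers in one operation, while the aryl silyl ether is inert.

Step 6
Reactants: 7 5-{2-[4-(triisopropylsilyloxy)phenyl]ethyl}benzene-1,3-diol; 8 3-methylbut-2-enal
Product: 10 2,2-dimethyl-7-{2-[4-(triisopropylsilyloxy)phenyl]ethyl}-2H-chromen-5-ol, via ortho-quinone methide 9 (not isolated)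
Conditions: 8 (1.1 equiv, slow addition), ethylenediammonium diacetate (10 mol%), toluene, reflux
Reagents that add atoms: none
Why: Amine-catalysed aldol-type condensation of the enal at the resorcinol carbon flanked by both hydroxyls, dehydration to the ortho-quinone methide and oxa-6π-electrocyclisation give the 5-hydroxy-7-alkyl-2H-chromene, the regiochemistry seen in cannabichromene-type syntheses.

Step 7
Reactants: 10 2,2-dimethyl-7-{2-[4-(triisopropylsilyloxy)phenyl]ethyl}-2H-chromen-5-ol; 11 3-chloro-3-methylbut-1-yne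
Product: 12 2,2-dimethyl-5-[(2-methylbut-3-yn-2-yl)oxy]-7-{2-[4-(triisopropylsilyloxy)phenyl]ethyl}-2H-chromene
Conditions: DBU, CuCl2·2H2O (0.5 mol%), MeCN, 0 °C
Reagents that add atoms: none
Why: Copper-catalysed O-alkylation of the phenol with the tertiary propargylic chloride gives the 1,1-dimethylpropargyl aryl ether cleanly at 0 °C, well below the temperature of any propargyl Claisen.

Step 8
Reactants: 12 2,2-dimethyl-5-[(2-methylbut-3-yn-2-yl)oxy]-7-{2-[4-(triisopropylsilyloxy)phenyl]ethyl}-2H-chromene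
Product: 13 2,2-dimethyl-5-[(2-methylbut-3-en-2-yl)oxy]-7-{2-[4-(triisopropylsilyloxy)phenyl]ethyl}-2H-chromene
Conditions: H2 (1 atm), Pd/CaCO3 poisoned with Pb(OAc)2 (Lindlar catalyst), quinoline, EtOAc, rt, stop at 1 equiv H2
Reagents that add atoms: none
Why: Lindlar semi-hydrogenation reduces the terminal alkyne to the vinyl group and does not touch the conjugated chromene alkene.

Step 9
Reactants: 13 2,2-dimethyl-5-[(2-methylbut-3-en-2-yl)oxy]-7-{2-[4-(triisopropylsilyloxy)phenyl]ethyl}-2H-chromene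
Product: 15 2,2-dimethyl-6-(3-methylbut-2-en-1-yl)-7-{2-[4-(triisopropylsilyloxy)phenyl]ethyl}-2H-chromen-5-ol, via cyclohexadienone 14 (not isolated)
Conditions: N,N-diethylaniline, 130 °C, Ar
Reagents that add atoms: none
Why: Aromatic Claisen [3,3] rearrangement moves the allyl unit with inversion to the only unsubstituted ortho carbon (C6), so the tertiary ether becomes the linear prenyl group, and tautomerisation of the racemic dienone restores the phenol.

Step 10
Reactants: 15 2,2-dimethyl-6-(3-methylbut-2-en-1-yl)-7-{2-[4-(triisopropylsilyloxy)phenyl]ethyl}-2H-chromen-5-ol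
Product: 16 7-[2-(4-hydroxyphenyl)ethyl]-2,2-dimethyl-6-(3-methylbut-2-en-1-yl)-2H-chromen-5-ol (target)
Conditions: Bu4NF, AcOH (1:1), THF, 0 °C to rt
Reagents that add atoms: none
Why: Buffered fluoride desilylation frees the phenol under non-acidic conditions, so the ortho-prenyl phenol cannot cyclise to a chroman and the chromene is untouched.

**Compound list**
1 | 3,5-bis(benzyloxy)benzaldehyde | O=Cc1cc(OCc2ccccc2)cc(OCc2ccccc2)c1 | starting material
2 | (4-hydroxyphenyl)acetic acid | OC(=O)Cc1ccc(O)cc1 | starting material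
3 | (2E)-2-[4-(acetyloxy)phenyl]-3-[3,5-bis(benzyloxy)phenyl]prop-2-enoic acid | OC(=O)/C(=C/c1cc(OCc2ccccc2)cc(OCc2ccccc2)c1)c1ccc(OC(C)=O)cc1 | intermediate
4 | (2E)-3-[3,5-bis(benzyloxy)phenyl]-2-(4-hydroxyphenyl)prop-2-enoic acid | OC(=O)/C(=C/c1cc(OCc2ccccc2)cc(OCc2ccccc2)c1)c1ccc(O)cc1 | intermediate
5 | 4-{(Z)-2-[3,5-bis(benzyloxy)phenyl]ethenyl}phenol | Oc1ccc(/C=C\c2cc(OCc3ccccc3)cc(OCc3ccccc3)c2)cc1 | intermediate
6 | {4-[(Z)-2-(3,5-bis(benzyloxy)phenyl)ethenyl]phenoxy}tri(propan-2-yl)silane | CC(C)[Si](Oc1ccc(/C=C\c2cc(OCc3ccccc3)cc(OCc3ccccc3)c2)cc1)(C(C)C)C(C)C | intermediate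
7 | 5-{2-[4-(triisopropylsilyloxy)phenyl]ethyl}benzene-1,3-diol | CC(C)[Si](Oc1ccc(CCc2cc(O)cc(O)c2)cc1)(C(C)C)C(C)C | intermediate
8 | 3-methylbut-2-enal | CC(C)=CC=O | starting material
9 | 5-hydroxy-6-(3-methylbut-2-en-1-ylidene)-3-{2-[4-(triisopropylsilyloxy)phenyl]ethyl}cyclohexa-2,4-dien-1-one (ortho-quinone methide) | O=C1C=C(CCc2ccc(O[Si](C(C)C)(C(C)C)C(C)C)cc2)C=C(O)C1=CC=C(C)C | intermediate
10 | 2,2-dimethyl-7-{2-[4-(triisopropylsilyloxy)phenyl]ethyl}-2H-chromen-5-ol | CC1(C)C=Cc2c(O)cc(CCc3ccc(O[Si](C(C)C)(C(C)C)C(C)C)cc3)cc2O1 | intermediate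
11 | 3-chloro-3-methylbut-1-yne | C#CC(C)(C)Cl | starting material
12 | 2,2-dimethyl-5-[(2-methylbut-3-yn-2-yl)oxy]-7-{2-[4-(triisopropylsilyloxy)phenyl]ethyl}-2H-chromene | C#CC(C)(C)Oc1cc(CCc2ccc(O[Si](C(C)C)(C(C)C)C(C)C)cc2)cc2OC(C)(C)C=Cc12 | intermediate
13 | 2,2-dimethyl-5-[(2-methylbut-3-en-2-yl)oxy]-7-{2-[4-(triisopropylsilyloxy)phenyl]ethyl}-2H-chromene | C=CC(C)(C)Oc1cc(CCc2ccc(O[Si](C(C)C)(C(C)C)C(C)C)cc2)cc2OC(C)(C)C=Cc12 | intermediate
14 | 2,2-dimethyl-6-(3-methylbut-2-en-1-yl)-7-{2-[4-(triisopropylsilyloxy)phenyl]ethyl}-2H-chromen-5(6H)-one (racemic cyclohexadienone) | CC(C)=CCC1C(=O)C2=C(C=C1CCc1ccc(O[Si](C(C)C)(C(C)C)C(C)C)cc1)OC(C)(C)C=C2 | intermediate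
15 | 2,2-dimethyl-6-(3-methylbut-2-en-1-yl)-7-{2-[4-(triisopropylsilyloxy)phenyl]ethyl}-2H-chromen-5-ol | CC(C)=CCc1c(CCc2ccc(O[Si](C(C)C)(C(C)C)C(C)C)cc2)cc2c(c1O)C=CC(C)(C)O2 | intermediate
16 | 7-[2-(4-hydroxyphenyl)ethyl]-2,2-dimethyl-6-(3-methylbut-2-en-1-yl)-2H-chromen-5-ol | CC(C)=CCc1c(CCc2ccc(O)cc2)cc2c(c1O)C=CC(C)(C)O2 | target

**Totals**
Total step count: 10. Longest linear sequence: 10 steps (from 1 or 2 to 16).

**Three steps most likely to fail, with fallbacks**

Step 3 (decarboxylation at 200 °C; risk of tar and partial debenzylation). The fallback sets out from 1 and 2 and returns at 6. It keeps the same central bond but makes it by an aldol addition, so that CO2 and OH leave together under mild conditions. Acid 2 is persilylated (TIPSCl, imidazole, DMF) to triisopropylsilyl [4-(triisopropylsilyloxy)phenyl]acetate F1, and the silyl ester is hydrolysed in the same flask (K2CO3, aqueous MeOH) to [4-(triisopropylsilyloxy)phenyl]acetic acid F2. Its dianion (LiN(iPr)2, 2.2 equiv, THF, −78 °C) adds to aldehyde 1 in an Ivanov aldol reaction to give mainly threo, racemic 3-[3,5-bis(benzyloxy)phenyl]-3-hydroxy-2-[4-(triisopropylsilyloxy)phenyl]propanoic acid F3. Decarboxylative dehydration with N,N-dimethylformamide dimethyl acetal (CHCl3, 60 °C, anti elimination) then gives stilbene 6; any loss of geometric purity does not matter because step 5 saturates the double bond.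

Step 6 (chromene annulation; risk of the regioisomer from attack next to the side chain and of double annulation). The fallback sets out from 7 and returns at 10, with regiocontrol by directed metalation. Resorcinol 7 is converted (MOMCl, iPr2NEt, CH2Cl2) to 1,3-bis(methoxymethoxy)-5-{2-[4-(triisopropylsilyloxy)phenyl]ethyl}benzene F4. Lithiation between the two acetal oxygens (n-BuLi, THF, 0 °C) and addition to enal 8 at −78 °C give racemic 1-{2,6-bis(methoxymethoxy)-4-[2-(4-(triisopropylsilyloxy)phenyl)ethyl]phenyl}-3-methylbut-2-en-1-ol F5. TsOH·H2O (cat.) in MeOH at 50 °C ionises the allylic benzylic alcohol, closes the pyran ring onto the tertiary allyl terminus and removes both acetals, giving 10.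

Step 9 (Claisen rearrangement; risk of isoprene loss back to 10 and of migration on to C8). The fallback sets out from 10 and returns at 15 without a sigmatropic step. The sodium phenoxide of 10 (NaH, toluene, 0 °C) is C-alkylated with 1-bromo-3-methylbut-2-ene; in a non-polar solvent the tight ion pair directs alkylation to the ortho carbon, and C6 is the only free one. This gives 15 directly, separable from the O-prenyl ether.

**Further compounds**
F1 | step 3 | triisopropylsilyl [4-(triisopropylsilyloxy)phenyl]acetate | CC(C)[Si](OC(=O)Cc1ccc(O[Si](C(C)C)(C(C)C)C(C)C)cc1)(C(C)C)C(C)C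
F2 | step 3 | [4-(triisopropylsilyloxy)phenyl]acetic acid | CC(C)[Si](Oc1ccc(CC(=O)O)cc1)(C(C)C)C(C)C
F3 | step 3 | (2RS,3SR)-3-[3,5-bis(benzyloxy)phenyl]-3-hydroxy-2-[4-(triisopropylsilyloxy)phenyl]propanoic acid (racemic, one enantiomer drawn) | OC(=O)[C@@H](c1ccc(O[Si](C(C)C)(C(C)C)C(C)C)cc1)[C@@H](O)c1cc(OCc2ccccc2)cc(OCc2ccccc2)c1
F4 | step 6 | 1,3-bis(methoxymethoxy)-5-{2-[4-(triisopropylsilyloxy)phenyl]ethyl}benzene | COCOc1cc(CCc2ccc(O[Si](C(C)C)(C(C)C)C(C)C)cc2)cc(OCOC)c1
F5 | step 6 | 1-{2,6-bis(methoxymethoxy)-4-[2-(4-(triisopropylsilyloxy)phenyl)ethyl]phenyl}-3-methylbut-2-en-1-ol (racemic) | COCOc1cc(CCc2ccc(O[Si](C(C)C)(C(C)C)C(C)C)cc2)cc(OCOC)c1C(O)C=C(C)C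
F0 | step 9 | none | none
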